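Cuts, in retrosynthetic order: the three benzyl ethers; the ester C–O bond from ring A to the C4 oxygen of ring B; the C5=C6 bond of ring B; the ester C–O bond from ring B to ring C; the C3–C4 bond; the C1–C6 bond.
Enabling feature: ring B is numbered C1 (acyl-bearing), C2 (OMe), C3 (H), C4 (O), C5 (H), C6 (CH3). C5–C6 is the only ring bond with no oxygen on either carbon, and it joins a CH to the methyl-bearing carbon. It can therefore be a trisubstituted alkene closed by metathesis of a vinyl ketone (C4, C5) with an isopropenyl group (C6), after which the C4 ketone enolises to the phenol.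
Forward: rings A and C come ready-made from methyl orsellinate. The open ring B chain is grown on 2,2,6-trimethyl-1,3-dioxin-4-one (isopropenyl by cross-coupling, acrolein by vinylogous aldol), passed to the ring C phenol as an acylketene, O-methylated, oxidised and ring-closed. Ring B is the only ring made; ring A is joined last and the benzyl groups are then removed.
Stereochemistry: the target has no stereocentre. The only stereochemical element of the route is the Z geometry of the tetrasubstituted C1=C2 enol ether, taken from the hydrogen-bonded enol on O-methylation. The racemic C4 carbinol is erased by oxidation.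

Key step: step 12

Remark: every compound carrying the C4 carbinol carbon is racemic. The β-keto ester of step 8 is drawn as its keto tautomer, although it should react through the chelated enol.

Step 1
Reactants: 1 methyl orsellinate (methyl 2,4-dihydroxy-6-methylbenzoate)
Product: 2 methyl 2-hydroxy-6-methyl-4-(pivaloyloxy)benzoate
Conditions: PivCl (1.05 equiv), Et3N, CH2Cl2, 0 °C
Reagents that add atoms: pivaloyl chloride, CC(C)(C)C(=O)Cl
Why: Selective O-acylation of a phenol: the C2 hydroxyl is tied up in a hydrogen bond to the neighbouring ester carbonyl, so the bulky acid chloride should reach only the free C4 hydroxyl.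

Step 2
Reactants: 2 methyl 2-hydroxy-6-methyl-4-(pivaloyloxy)benzoate
Product: 3 methyl 2-(benzyloxy)-6-methyl-4-(pivaloyloxy)benzoate
Conditions: BnBr, K2CO3, DMF, 60 °C
Reagents that add atoms: benzyl bromide, BrCc1ccccc1
Why: Williamson ether synthesis: carbonate in DMF deprotonates the remaining chelated phenol, which is benzylated, while the hindered aryl pivalate survives the anhydrous base.

Step 3
Reactants: 3 methyl 2-(benzyloxy)-6-methyl-4-(pivaloyloxy)benzoate
Product: 4 methyl 2-(benzyloxy)-4-hydroxy-6-methylbenzoate
Conditions: NaOMe, MeOH, 0 °C to rt; AcOH quench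
Reagents that add atoms: none
Why: Base-mediated transesterification: methoxide attacks the activated aryl pivalate much faster than the di-ortho-substituted methyl benzoate, where exchange would be degenerate anyway, and the benzyl ether is inert.

Step 4
Reactants: 5 2,2,6-trimethyl-4H-1,3-dioxin-4-one
Product: 6 5-iodo-2,2,6-trimethyl-4H-1,3-dioxin-4-one
Conditions: NIS, AcOH, rt, dark
Reagents that add atoms: N-iodosuccinimide, O=C1CCC(=O)N1I
Why: Electrophilic halogenation of a vinylogous carbonate: C5 of the heterocycle is the nucleophilic α-carbon of the enol ether, and iodination followed by proton loss restores the conjugated ring.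

Step 5
Reactants: 6 5-iodo-2,2,6-trimethyl-4H-1,3-dioxin-4-one; 7 isopropenylboronic acid pinacol ester
Product: 8 2,2,6-trimethyl-5-(prop-1-en-2-yl)-4H-1,3-dioxin-4-one
Conditions: PdCl2(dppf) (5 mol %), K2CO3, THF/H2O, 60 °C
Reagents that add atoms: none
Why: Suzuki–Miyaura coupling: zerovalent palladium formed in the flask inserts into the electron-poor carbon–iodine bond, and transmetalation from the boronate and reductive elimination form the bond that becomes C1–C6 of ring B, below the temperature at which the dioxinone starts to cyclorevert.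

Step 6
Reactants: 8 2,2,6-trimethyl-5-(prop-1-en-2-yl)-4H-1,3-dioxin-4-one; 9 acrolein
Product: 11 6-(2-hydroxybut-3-en-1-yl)-2,2-dimethyl-5-(prop-1-en-2-yl)-4H-1,3-dioxin-4-one (racemic), via lithium dienolate 10 (not isolated)
Conditions: LiN(iPr)2, THF, −78 °C; then 9, −78 °C; AcOH quench
Reagents that add atoms: none
Why: Vinylogous aldol addition of a dioxinone dienolate: only the ring C6 methyl is acidified by the vinylogous ester, the fully substituted α-position leaves only the exocyclic γ-carbon for attack, and the hard lithium dienolate adds 1,2 to acrolein to give a racemic carbinol that step 11 erases.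

Step 7
Reactants: 11 6-(2-hydroxybut-3-en-1-yl)-2,2-dimethyl-5-(prop-1-en-2-yl)-4H-1,3-dioxin-4-one
Product: 12 6-{2-[(tert-butyldimethylsilyl)oxy]but-3-en-1-yl}-2,2-dimethyl-5-(prop-1-en-2-yl)-4H-1,3-dioxin-4-one (racemic)
Conditions: TBSCl, imidazole, DMF, rt
Reagents that add atoms: tert-butyldimethylsilyl chloride, CC(C)(C)[Si](C)(C)Cl
Why: Imidazole-promoted silyl ether formation masks the hydroxyl, which would otherwise capture the ketene of the next step intramolecularly to give a lactone.

Step 8
Reactants: 12 silyl-protected dioxinone; 4 methyl 2-(benzyloxy)-4-hydroxy-6-methylbenzoate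
Product: 14 3-(benzyloxy)-4-(methoxycarbonyl)-5-methylphenyl 5-[(tert-butyldimethylsilyl)oxy]-3-oxo-2-(prop-1-en-2-yl)hept-6-enoate (keto/enol and diastereomer mixture), via acylketene 13 (not isolated)
Conditions: toluene, 110 °C, slow N2 stream to carry off acetone
Reagents that add atoms: none
Why: Dioxinone thermolysis and ketene capture: retro-hetero-Diels–Alder loss of acetone gives acylketene 13, and the only free hydroxyl present, the C4 phenol of ring C, adds through a cyclic transition state that delivers the hydrogen-bonded enol of the aryl β-keto ester under neutral conditions that spare the silyl ether, benzyl ether and methyl ester.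

Step 9
Reactants: 14 aryl β-keto ester
Product: 15 3-(benzyloxy)-4-(methoxycarbonyl)-5-methylphenyl (2Z)-5-[(tert-butyldimethylsilyl)oxy]-3-methoxy-2-(prop-1-en-2-yl)hepta-2,6-dienoate (racemic)
Conditions: CH2N2, Et2O, 0 °C to rt; base-washed glassware, Et3N-deactivated silica
Reagents that add atoms: diazomethane, C=[N+]=[N-]
Why: O-methylation of an enol with diazomethane: the acidic chelated enol, favoured by conjugation with the isopropenyl group and by the aryl ester, protonates the reagent, and the tight methyldiazonium–enolate pair should collapse at that same oxygen before the C1–C2 bond can turn, which places OMe cis to the ester (Z) and both future ring arms on one side, at a stage where no electron-poor terminal alkene is present to take up the dipole.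

Step 10
Reactants: 15 (Z)-enol ether silyl ether
Product: 16 3-(benzyloxy)-4-(methoxycarbonyl)-5-methylphenyl (2Z)-5-hydroxy-3-methoxy-2-(prop-1-en-2-yl)hepta-2,6-dienoate (racemic)
Conditions: HF·pyridine, pyridine, THF, 0 °C to rt
Reagents that add atoms: none
Why: Fluoride-driven desilylation under buffered conditions should leave the aryl ester, benzyl ether and vinylogous carbonate untouched, and in the Z isomer the liberated hydroxyl points away from the aryl ester and cannot lactonise.

Step 11
Reactants: 16 (Z)-enol ether allylic alcohol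
Product: 17 3-(benzyloxy)-4-(methoxycarbonyl)-5-methylphenyl (2Z)-3-methoxy-5-oxo-2-(prop-1-en-2-yl)hepta-2,6-dienoate
Conditions: Dess–Martin periodinane, CH2Cl2, 0 °C to rt
Reagents that add atoms: none
Why: Dess–Martin oxidation converts the allylic alcohol into the vinyl ketone under near-neutral, non-aqueous conditions, and the sensitive skipped enone is only passed through a short pad of deactivated silica and used at once.

Step 12
Reactants: 17 acyclic trienone enol ether ester
Product: 19 methyl 2-(benzyloxy)-4-[(4-hydroxy-2-methoxy-6-methylbenzoyl)oxy]-6-methylbenzoate, via ring B cyclohexadienone 18 (not isolated)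
Conditions: second-generation Hoveyda–Grubbs catalyst RuCl2(H2IMes)(=CH-C6H4-2-OiPr) (5–10 mol %), toluene (0.005 M), 80 °C, argon sparge
Reagents that add atoms: none
Why: The ruthenium alkylidene exchanges with one of the two terminal methylene groups, the tethered second alkene adds to give a ruthenacyclobutane, and cycloreversion releases ethene and forms the C5=C6 double bond, after which dienone 18, the keto tautomer of a phenol, enolises through its doubly activated C3 methylene and becomes aromatic irreversibly. The closest known reaction type is the ring-closing metathesis/tautomerisation of acyclic trienones to phenols, together with the closure of vinyl ketones onto 1,1-disubstituted alkenes to give 3-methylcyclohexenones. Ring B closes as a six-membered carbocycle from a 1,7-diene, the new endocyclic bond joining the former vinyl CH (C5) to the former isopropenyl carbon (C6). No stereocentre is formed. The step needs ring closure to win over cross-metathesis and needs the catalyst to ignore the third alkene: the Z enol ether holds both arms on the same side of C1=C2, the enone and the gem-disubstituted alkene are both poor homodimerisation partners, high dilution helps, and the tetrasubstituted push–pull C1=C2 bond is too hindered and polarised to enter metathesis. Because OMe (C2), the ester to ring C (C1) and the methyl group (C6) are already fixed on the chain, the only free phenol that appears is the one at C4.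

Step 13
Reactants: 1 methyl orsellinate
Product: 20 methyl 2,4-bis(benzyloxy)-6-methylbenzoate
Conditions: BnBr (2.5 equiv), K2CO3, DMF, 60 °C
Reagents that add atoms: benzyl bromide, BrCc1ccccc1
Why: Double Williamson ether synthesis, in which excess bromide and warm DMF also alkylate the chelated C2 hydroxyl.

Step 14
Reactants: 20 methyl 2,4-bis(benzyloxy)-6-methylbenzoate
Product: 21 2,4-bis(benzyloxy)-6-methylbenzoic acid
Conditions: KOH, DMSO/H2O, 90 °C; then aq HCl
Reagents that add atoms: potassium hydroxide, [K+].[OH-]
Why: Saponification: the di-ortho-substituted ester needs hot hydroxide in aqueous DMSO, conditions that benzyl ethers tolerate.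

Step 15
Reactants: 21 2,4-bis(benzyloxy)-6-methylbenzoic acid; 19 didepside with free ring B C4 phenol
Product: 23 methyl 2-(benzyloxy)-4-({4-[(2,4-bis(benzyloxy)-6-methylbenzoyl)oxy]-2-methoxy-6-methylbenzoyl}oxy)-6-methylbenzoate, via acyl trifluoroacetate 22 (not isolated)
Conditions: (CF3CO)2O, toluene, rt
Reagents that add atoms: none
Why: Mixed-anhydride esterification as used for depside coupling: trifluoroacetic anhydride turns the hindered, electron-rich acid into acyl trifluoroacetate 22, which acylates the only free hydroxyl of 19 under acidic conditions that avoid phenoxide-induced scrambling of the existing aryl ester.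

Step 16
Reactants: 23 tribenzyl tridepside
Product: 24 methyl 4-({4-[(2,4-dihydroxy-6-methylbenzoyl)oxy]-2-methoxy-6-methylbenzoyl}oxy)-2-hydroxy-6-methylbenzoate (CNP0563156.0)
Conditions: H2 (1 atm), Pd/C, EtOAc, rt
Reagents that add atoms: none
Why: Catalytic hydrogenolysis cleaves the three benzyl ethers under neutral conditions and leaves the two aryl esters, the methyl ester and the methyl ether intact.

Compound list
1 | methyl orsellinate | COC(=O)c1c(C)cc(O)cc1O | starting material
2 | methyl 2-hydroxy-6-methyl-4-(pivaloyloxy)benzoate | COC(=O)c1c(C)cc(OC(=O)C(C)(C)C)cc1O | intermediate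
3 | methyl 2-(benzyloxy)-6-methyl-4-(pivaloyloxy)benzoate | COC(=O)c1c(C)cc(OC(=O)C(C)(C)C)cc1OCc1ccccc1 | intermediate
4 | methyl 2-(benzyloxy)-4-hydroxy-6-methylbenzoate | COC(=O)c1c(C)cc(O)cc1OCc1ccccc1 | intermediate
5 | 2,2,6-trimethyl-4H-1,3-dioxin-4-one | CC1=CC(=O)OC(C)(C)O1 | starting material
6 | 5-iodo-2,2,6-trimethyl-4H-1,3-dioxin-4-one | CC1=C(I)C(=O)OC(C)(C)O1 | intermediate
7 | isopropenylboronic acid pinacol ester | C=C(C)B1OC(C)(C)C(C)(C)O1 | starting material
8 | 2,2,6-trimethyl-5-(prop-1-en-2-yl)-4H-1,3-dioxin-4-one | CC1=C(C(C)=C)C(=O)OC(C)(C)O1 | intermediate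
9 | acrolein | C=CC=O | starting material
10 | lithium dienolate of 8 (not isolated) | [Li+].C=C1OC(C)(C)OC([O-])=C1C(C)=C | intermediate
11 | 6-(2-hydroxybut-3-en-1-yl)-2,2-dimethyl-5-(prop-1-en-2-yl)-4H-1,3-dioxin-4-one, racemic | C=CC(O)CC1=C(C(C)=C)C(=O)OC(C)(C)O1 | intermediate
12 | TBS ether of 11, racemic | C=CC(O[Si](C)(C)C(C)(C)C)CC1=C(C(C)=C)C(=O)OC(C)(C)O1 | intermediate
13 | acylketene from 12 (not isolated) | C=CC(O[Si](C)(C)C(C)(C)C)CC(=O)C(=C=O)C(C)=C | intermediate
14 | aryl β-keto ester, keto tautomer drawn | C=CC(O[Si](C)(C)C(C)(C)C)CC(=O)C(C(C)=C)C(=O)Oc1cc(C)c(C(=O)OC)c(OCc2ccccc2)c1 | intermediate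
15 | (2Z)-methyl enol ether, TBS ether, racemic | C=CC(O[Si](C)(C)C(C)(C)C)C/C(OC)=C(\C(C)=C)C(=O)Oc1cc(C)c(C(=O)OC)c(OCc2ccccc2)c1 | intermediate
16 | (2Z)-methyl enol ether, allylic alcohol, racemic | C=CC(O)C/C(OC)=C(\C(C)=C)C(=O)Oc1cc(C)c(C(=O)OC)c(OCc2ccccc2)c1 | intermediate
17 | (2Z)-trienone enol ether ester (metathesis precursor) | C=CC(=O)C/C(OC)=C(\C(C)=C)C(=O)Oc1cc(C)c(C(=O)OC)c(OCc2ccccc2)c1 | intermediate
18 | aryl 2-methoxy-6-methyl-4-oxocyclohexa-1,5-diene-1-carboxylate (not isolated) | COC1=C(C(=O)Oc2cc(C)c(C(=O)OC)c(OCc3ccccc3)c2)C(C)=CC(=O)C1 | intermediate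
19 | benzyl-protected didepside with free ring B C4 phenol | COC(=O)c1c(C)cc(OC(=O)c2c(C)cc(O)cc2OC)cc1OCc1ccccc1 | intermediate
20 | methyl 2,4-bis(benzyloxy)-6-methylbenzoate | COC(=O)c1c(C)cc(OCc2ccccc2)cc1OCc1ccccc1 | intermediate
21 | 2,4-bis(benzyloxy)-6-methylbenzoic acid | OC(=O)c1c(C)cc(OCc2ccccc2)cc1OCc1ccccc1 | intermediate
22 | 2,4-bis(benzyloxy)-6-methylbenzoic trifluoroacetic anhydride (not isolated) | O=C(OC(=O)C(F)(F)F)c1c(C)cc(OCc2ccccc2)cc1OCc1ccccc1 | intermediate
23 | tribenzyl tridepside | COC(=O)c1c(C)cc(OC(=O)c2c(C)cc(OC(=O)c3c(C)cc(OCc4ccccc4)cc3OCc3ccccc3)cc2OC)cc1OCc1ccccc1 | intermediate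
24 | CNP0563156.0 | COC(=O)c1c(C)cc(OC(=O)c2c(C)cc(OC(=O)c3c(C)cc(O)cc3O)cc2OC)cc1O | target

Total step count: 16.
Longest linear sequence: 11 steps (steps 4 to 12, then 15 and 16).

Steps most likely to fail

Step 9. Three processes may spoil it: methylation on carbon instead of oxygen, a sluggish reaction of a weakly enolised keto ester, or loss of the Z geometry through acid-catalysed rotation about C1–C2.
- The fallback postpones the methylation until ring B is aromatic. It sets out from 11.
- Dess–Martin oxidation gives 2,2-dimethyl-6-(2-oxobut-3-en-1-yl)-5-(prop-1-en-2-yl)-4H-1,3-dioxin-4-one F1.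
- Thermolysis in toluene with 4 passes through the vinyl keto acylketene F2 and gives the aryl 3,5-dioxo-2-(prop-1-en-2-yl)hept-6-enoate F3. In F3, C1 is sp3 or part of a freely tautomerising enol, so no alkene geometry has to be set.
- Ring-closing metathesis with the catalyst of step 12 gives the aryl 2-methyl-4,6-dioxocyclohex-2-ene-1-carboxylate F4, which enolises to the didepside with a ring B 2,4-diol F5.
- The unchelated C4 phenol is acylated selectively with 21 and trifluoroacetic anhydride (through 22) to the tridepside with a free chelated ring B C2 hydroxyl F6.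
- MeI and K2CO3 in acetone methylate this last phenol, and the route is rejoined at 23.

Step 12. The catalyst may load slowly on an electron-poor enone and a hindered diene terminus, so catalyst decay, oligomerisation of the vinyl ketone or tautomerisation of the skipped enone may take over.
- The fallback closes the ring one oxidation level lower. It sets out from 16, whose allylic alcohol alkene is the better metathesis partner.
- Ring closure with the same catalyst gives the aryl 4-hydroxy-2-methoxy-6-methylcyclohexa-1,5-diene-1-carboxylate F7.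
- F7 is oxidised without delay with MnO2 in CH2Cl2, under acid-free conditions that suppress dehydration, to dienone 18. This enolises, and the route is rejoined at 19.

Step 8. Capture of the hindered α-alkenyl acylketene by an electron-poor phenol may be slower than ketene dimerisation, electrocyclic closure of the vinylketene, or migration of the isopropenyl double bond into conjugation.
- The fallback attaches ring C by classical esterification instead. It sets out from 12.
- Thermolysis in toluene containing a large excess of allyl alcohol gives, through 13, the allyl β-keto ester F8.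
- Diazomethane gives the allyl (2Z)-enol ether ester F9.
- Pd(PPh3)4 and morpholine release the (2Z)-enol ether carboxylic acid F10.
- Steglich-type esterification of F10 with 4 (EDC, DMAP, CH2Cl2) rejoins the route at 15.

Further compounds
F1 | step 9 | 2,2-dimethyl-6-(2-oxobut-3-en-1-yl)-5-(prop-1-en-2-yl)-4H-1,3-dioxin-4-one | C=CC(=O)CC1=C(C(C)=C)C(=O)OC(C)(C)O1
F2 | step 9 | vinyl keto acylketene | C=CC(=O)CC(=O)C(=C=O)C(C)=C
F3 | step 9 | 3-(benzyloxy)-4-(methoxycarbonyl)-5-methylphenyl 3,5-dioxo-2-(prop-1-en-2-yl)hept-6-enoate | C=CC(=O)CC(=O)C(C(C)=C)C(=O)Oc1cc(C)c(C(=O)OC)c(OCc2ccccc2)c1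
F4 | step 9 | 3-(benzyloxy)-4-(methoxycarbonyl)-5-methylphenyl 2-methyl-4,6-dioxocyclohex-2-ene-1-carboxylate | O=C1CC(=O)C(C(=O)Oc2cc(C)c(C(=O)OC)c(OCc3ccccc3)c2)C(C)=C1
F5 | step 9 | methyl 2-(benzyloxy)-4-[(2,4-dihydroxy-6-methylbenzoyl)oxy]-6-methylbenzoate | COC(=O)c1c(C)cc(OC(=O)c2c(C)cc(O)cc2O)cc1OCc1ccccc1
F6 | step 9 | tribenzyl tridepside with free ring B C2 hydroxyl | COC(=O)c1c(C)cc(OC(=O)c2c(C)cc(OC(=O)c3c(C)cc(OCc4ccccc4)cc3OCc3ccccc3)cc2O)cc1OCc1ccccc1
F7 | step 12 | 3-(benzyloxy)-4-(methoxycarbonyl)-5-methylphenyl 4-hydroxy-2-methoxy-6-methylcyclohexa-1,5-diene-1-carboxylate, racemic | COC1=C(C(=O)Oc2cc(C)c(C(=O)OC)c(OCc3ccccc3)c2)C(C)=CC(O)C1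
F8 | step 8 | allyl 5-[(tert-butyldimethylsilyl)oxy]-3-oxo-2-(prop-1-en-2-yl)hept-6-enoate | C=CCOC(=O)C(C(C)=C)C(=O)CC(O[Si](C)(C)C(C)(C)C)C=C
F9 | step 8 | allyl (2Z)-5-[(tert-butyldimethylsilyl)oxy]-3-methoxy-2-(prop-1-en-2-yl)hepta-2,6-dienoate, racemic | C=CC(O[Si](C)(C)C(C)(C)C)C/C(OC)=C(\C(C)=C)C(=O)OCC=C
F10 | step 8 | (2Z)-5-[(tert-butyldimethylsilyl)oxy]-3-methoxy-2-(prop-1-en-2-yl)hepta-2,6-dienoic acid, racemic | C=CC(O[Si](C)(C)C(C)(C)C)C/C(OC)=C(\C(C)=C)C(=O)O
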